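Numbering used throughout: ring A is the central benzene ring. C1 carries the quinone-methide carbon, C2 the 4-hydroxyphenyl group, C3 and C4 are CH, C5 carries CH2OH and C6 the arylethynyl group.

## The problem

Selaginellin has no stereocentre, and its exocyclic C=C bond sits on a symmetric cyclohexadienone, so the synthesis has only connectivity to solve. Ring A carries four different carbon substituents on the contiguous carbons C5, C6, C1 and C2 (hydroxymethyl, arylethynyl, diarylmethylidene, aryl), with C3 and C4 unsubstituted. No simple benzene has this pattern, and substitution chemistry on a preformed ring cannot tell these positions apart. C1 is the most crowded site: it bears a fully substituted carbon and is flanked by the C2 aryl and the C6 alkynyl group. The quinone methide is the dehydrated form of a triaryl carbinol with two 4-hydroxyphenyl groups; it is an electrophile and has to be unveiled last, from protected phenols, without harming the alkyne or the benzylic alcohol. The alkyne lies between two benzylic C–O carbons (on C5 and on C1) whose alkoxides can add across it under strong base or π-acidic metals. The feature that opens the problem is the ortho pair C5–CH2–O and C6–C(alkyne): on paper they close through oxygen to a five-membered lactone, C5–CH2–O–C(=O)–C6, whose carbonyl carbon is the future first alkyne carbon. With C3–C4 as the inner carbons of a 1,3-diene and a carbonyl-level carbon on C1, ring A is then the dehydrogenated intramolecular Diels–Alder adduct of a 2,4-dienyl ynoate.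

## Retrosynthesis

**19 ⇒ 17.** The quinone methide is taken back to the triaryl carbinol 17 with three phenols masked as MOM ethers. Only C–O bonds are cut. The forward step needs acid strong enough to cleave aryl MOM ethers and ionise the carbinol (to cation 18), but not to hydrate the alkyne.

**17 ⇒ 15 + 16, and 15 ⇒ 14 ⇒ 13.** The C(sp)–aryl bond is cut to terminal alkyne 15 and 4-iodophenol 16. The terminal alkyne carbon is then removed, leaving the aldehyde-level carbon of lactol 14, which is the half-reduced form of lactone 13. This is preferred over cutting the C6–C(sp) bond because the lactone carbonyl carbon is already on C6 from the ring synthesis. The forward steps are a lactone half-reduction, a one-carbon diazophosphonate homologation of a lactol, and a room-temperature Sonogashira coupling.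

**13 ⇒ 10 + 11.** The lactone 13 is a phthalein-type 3,3-diarylphthalide. It is cut at one aryl–C(carbinol) bond to diaryl ketone 10 and aryl bromide 11. Forward, the tertiary alkoxide 12 formed at the C1 substituent should take over the lactone carbonyl on C6 from the C5–CH2–O oxygen, releasing the CH2OH group. The step requires addition to the ketone in preference to the lactone.

**10 ⇒ 8 (key disconnection).** Ring A is cut at C1–C2 and C5–C6, with the aromatic ring taken back to cyclohexadiene 9. The precursor is the acyclic ester 8: an (E,E)-5-arylpentadienyl ester of an aroylpropiolic acid. Against the neighbouring cuts (aryl–aryl, aryl–alkynyl, aryl–carbonyl on a preformed ring), this cut creates the whole 1,2,3,4-pattern in one operation, and the ester tether allows only one orientation. The forward reaction must bring the ester into its s-cis conformation, cyclise, and be followed by dehydrogenation.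

**8 ⇒ 7 ⇒ 6 + 1; 6 ⇒ 4 + 5; 4 ⇒ 3 ⇒ 1 + 2.** The ynone comes from propargylic alcohol 7, made from propiolate 6 and aldehyde 1. Ester 6 comes from dienol 4 and propiolic acid 5. Dienol 4 comes from aldehyde 1 and phosphonate 2 via dienoate 3. All carbons of ring A and its four substituents therefore derive from 1 (used twice), 2, 5, 11, 16 and one diazo carbon.

## Roads not taken

**Alternative 1: decorate a preformed benzene by cross-coupling (the obvious route).** The cuts are the C2–aryl bond, the C6–alkynyl bond and both aryl–C(carbinol) bonds. Forward, the dihalobenzoate A1 would undergo Suzuki coupling at C–I and Sonogashira coupling at C–Br to give ester A2, followed by double addition of an aryllithium and deprotection.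
- A1 is itself a 1,2,3,4-tetrasubstituted benzene with two different halogens flanking an ester. Making it regioselectively takes several steps, so the substitution pattern is moved into the starting material, not solved.
- Every bond-forming step occurs at a position flanking C1. The last is a double addition to a 2,6-disubstituted benzoate, where the second addition to the intermediate ketone is slow.
- The chosen plan builds the crowded ring from an acyclic ester instead.

**Alternative 2: aryne three-component coupling.** The C2–aryl and C1–C(carbinol) bonds are cut together. Forward, iodide–magnesium exchange on fluoro-iodide A3 would give the 3-alkynylbenzyne A4; an aryl Grignard reagent would add at C2, and the C1-magnesium species would be trapped by a diaryl ketone to give carbinol A5.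
- A3 already holds three of the four contiguous groups plus a leaving group, so the precursor is hardly simpler than the product. It would need a metalation between fluorine and the alkynyl group whose site selectivity is not assured.
- The sense of addition to A4 rests only on the modest inductive pull of an sp-carbon substituent.
- The doubly flanked arylmagnesium must then attack a diaryl ketone, a hindered union.
- The tether of the chosen route fixes by geometry what this route leaves to a weak electronic bias.

**Alternative 3: untethered Diels–Alder with the alkyne already in place.** The same ring bonds are cut (C1–C2 and C5–C6). Forward, dienol 4 and diynone A6 would react and be dehydrogenated to ketone A7, saving the three steps that turn the lactone into the alkyne.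
- Regiochemistry would depend on frontier-orbital polarisation of a dienophile with conjugating groups at both ends and a diene substituted at both termini.
- The two triple bonds of A6 compete, and A7 still carries a dienophilic alkyne.
- A 1,4-disubstituted diene and a disubstituted alkyne combine slowly in bimolecular fashion, and a cross-conjugated diynone tends to oligomerise under these conditions.
- The ester tether buys certainty of orientation and an entropic advantage, and its three atoms end up in the target.

Key step: step 6

Assumption: 4-(methoxymethoxy)benzaldehyde 1 and 1-bromo-4-(methoxymethoxy)benzene 11 are taken as catalogue compounds; each is otherwise one MOMCl/iPr2NEt step from 4-hydroxybenzaldehyde or 4-bromophenol.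

## Route

**Step 1**
Reactants: 1 4-(methoxymethoxy)benzaldehyde; 2 triethyl 4-phosphonocrotonate
Product: 3 ethyl (2E,4E)-5-[4-(methoxymethoxy)phenyl]penta-2,4-dienoate
Conditions: LiN(SiMe3)2, THF, −78 to 0 °C
Reagents that add atoms: none
Why: Vinylogous Horner–Wadsworth–Emmons olefination; the allylic phosphonate anion reacts at its α-carbon with aromatic aldehydes, and reversible addition should give the E-configured new double bond, the 2E geometry being carried in from 2.

**Step 2**
Reactants: 3 ethyl (2E,4E)-5-[4-(methoxymethoxy)phenyl]penta-2,4-dienoate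
Product: 4 (2E,4E)-5-[4-(methoxymethoxy)phenyl]penta-2,4-dien-1-ol
Conditions: iBu2AlH, CH2Cl2, −78 °C; aq. KNaC4H4O6
Reagents that add atoms: none
Why: 1,2-Reduction of a conjugated ester to the allylic alcohol with DIBAL-H; conjugate reduction does not compete at −78 °C and the MOM acetal is inert.

**Step 3**
Reactants: 4 (2E,4E)-5-[4-(methoxymethoxy)phenyl]penta-2,4-dien-1-ol; 5 propiolic acid
Product: 6 (2E,4E)-5-[4-(methoxymethoxy)phenyl]penta-2,4-dien-1-yl prop-2-ynoate
Conditions: DCC, DMAP (cat.), CH2Cl2, −20 to 0 °C
Reagents that add atoms: none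
Why: Steglich esterification, run cold with little DMAP because propiolates are Michael acceptors and the electron-rich dienyl alcohol is acid-sensitive.

**Step 4**
Reactants: 6 (2E,4E)-5-[4-(methoxymethoxy)phenyl]penta-2,4-dien-1-yl prop-2-ynoate; 1 4-(methoxymethoxy)benzaldehyde
Product: 7 (2E,4E)-5-[4-(methoxymethoxy)phenyl]penta-2,4-dien-1-yl 4-hydroxy-4-[4-(methoxymethoxy)phenyl]but-2-ynoate
Conditions: LiN(SiMe3)2, THF, −78 °C; then 1; aq. NH4Cl, −78 °C
Reagents that add atoms: none
Why: Deprotonation of the propiolate C–H and 1,2-addition of the lithium acetylide to the aldehyde, the standard route to 4-hydroxy-2-ynoates; the acetylide is kept at −78 °C, where lithiated propiolate esters are stable. The new carbinol centre is racemic and is removed in step 5.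

**Step 5**
Reactants: 7 (2E,4E)-5-[4-(methoxymethoxy)phenyl]penta-2,4-dien-1-yl 4-hydroxy-4-[4-(methoxymethoxy)phenyl]but-2-ynoate
Product: 8 (2E,4E)-5-[4-(methoxymethoxy)phenyl]penta-2,4-dien-1-yl 4-[4-(methoxymethoxy)phenyl]-4-oxobut-2-ynoate
Conditions: MnO2, CH2Cl2, rt
Reagents that add atoms: none
Why: MnO2 oxidation of a benzylic–propargylic alcohol to the ynone; the neutral heterogeneous conditions should leave the electrophilic ynone ester and the diene untouched.

**Step 6**
Reactants: 8 (2E,4E)-5-[4-(methoxymethoxy)phenyl]penta-2,4-dien-1-yl 4-[4-(methoxymethoxy)phenyl]-4-oxobut-2-ynoate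
Product: 10 7-[4-(methoxymethoxy)benzoyl]-6-[4-(methoxymethoxy)phenyl]isobenzofuran-1(3H)-one, via cis-dihydrophthalide cycloadduct 9 (not isolated)
Conditions: PhCl (0.01 M), BHT (cat.), 130 °C; then DDQ, rt
Reagents that add atoms: none
Why: Intramolecular Diels–Alder reaction of a 2,4-dienyl alkynoate followed by dehydrogenation, the known route from such esters to phthalides. The (E,E)-diene adds suprafacially to the ynone triple bond, which carries a carbonyl group at each end and is therefore a strongly electron-poor dienophile matched to the aryl-substituted diene. The six-membered ring closes by [4+2] cycloaddition, forming ring A bonds C1–C2 and C5–C6; the five-membered lactone closes in the same event because its CH2–O–C(=O) atoms are the tether. The ester carbonyl carbon can therefore only end on C6 next to the CH2O-bearing C5, and the aroyl group on C1 next to the aryl-bearing C2. The styrene unit, the only other π system that could compete, cannot reach the alkyne through so short a tether. The two stereocentres of 9 (C3a and C6) are set cis by the E,E geometry and are both erased when DDQ abstracts the doubly allylic, benzylic C6 hydride and C3a loses a proton. The ester must reach its less stable s-cis conformation to cyclise, hence heat and high dilution; aromatisation makes the sequence irreversible.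

**Step 7**
Reactants: 10 7-[4-(methoxymethoxy)benzoyl]-6-[4-(methoxymethoxy)phenyl]isobenzofuran-1(3H)-one; 11 1-bromo-4-(methoxymethoxy)benzene
Product: 13 7-(hydroxymethyl)-3,3,4-tris[4-(methoxymethoxy)phenyl]isobenzofuran-1(3H)-one, via dichlorocerium tertiary alkoxide 12 (not isolated)
Conditions: 11, n-BuLi, THF, −78 °C; CeCl3, −78 °C; then 10, −78 to 0 °C; aq. NH4Cl
Reagents that add atoms: none
Why: Organocerium 1,2-addition to a hindered diaryl ketone beside an ester, following the classical aryl-metal addition to ortho-aroylbenzoates that gives 3,3-diarylphthalides. The weakly basic, oxophilic cerium reagent should prefer the ketone to the lactone. The tertiary alkoxide 12 lies over the lactone carbonyl and should transfer the acyl group to itself, giving the gem-diaryl lactone and freeing the primary alcohol.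

**Step 8**
Reactants: 13 7-(hydroxymethyl)-3,3,4-tris[4-(methoxymethoxy)phenyl]isobenzofuran-1(3H)-one
Product: 14 7-(hydroxymethyl)-3,3,4-tris[4-(methoxymethoxy)phenyl]-1,3-dihydroisobenzofuran-1-ol
Conditions: iBu2AlH (3 equiv), CH2Cl2, −78 °C; aq. KNaC4H4O6
Reagents that add atoms: none
Why: DIBAL-H half-reduction of a lactone to the lactol; the first equivalent is consumed by the primary alcohol and the aluminium hemiacetal is stable at −78 °C until work-up. The lactol carbon is a stereocentre of no consequence (racemic) and is destroyed in step 9.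

**Step 9**
Reactants: 14 7-(hydroxymethyl)-3,3,4-tris[4-(methoxymethoxy)phenyl]-1,3-dihydroisobenzofuran-1-ol
Product: 15 (2-ethynyl-3-{hydroxybis[4-(methoxymethoxy)phenyl]methyl}-4-[4-(methoxymethoxy)phenyl]phenyl)methanol
Conditions: dimethyl (1-diazo-2-oxopropyl)phosphonate, K2CO3, MeOH, 0 °C to rt
Reagents that add atoms: dimethyl (1-diazo-2-oxopropyl)phosphonate (Ohira–Bestmann reagent), CC(=O)C(=[N+]=[N-])P(=O)(OC)OC
Why: Ohira–Bestmann (Seyferth–Gilbert) homologation; the lactol equilibrates under base with the hydroxy aldehyde, which is intercepted by the diazomethylphosphonate anion formed in situ and gives the terminal alkyne after loss of N2 and a 1,2-hydrogen shift. Aryl MOM ethers are stable to K2CO3/MeOH, and at room temperature the flanking alkoxides should not add to the alkyne.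

**Step 10**
Reactants: 15 (2-ethynyl-3-{hydroxybis[4-(methoxymethoxy)phenyl]methyl}-4-[4-(methoxymethoxy)phenyl]phenyl)methanol; 16 4-iodophenol
Product: 17 4-{[2-(hydroxymethyl)-6-{hydroxybis[4-(methoxymethoxy)phenyl]methyl}-5-[4-(methoxymethoxy)phenyl]phenyl]ethynyl}phenol
Conditions: Pd(PPh3)2Cl2 (cat.), CuI (cat.), Et3N, THF, rt
Reagents that add atoms: none
Why: Sonogashira coupling of a terminal aryl alkyne with an aryl iodide; free phenol and alcohols are tolerated, and room temperature keeps cycloisomerisation of the hydroxyl groups onto the alkyne slow relative to coupling.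

**Step 11**
Reactants: 17 4-{[2-(hydroxymethyl)-6-{hydroxybis[4-(methoxymethoxy)phenyl]methyl}-5-[4-(methoxymethoxy)phenyl]phenyl]ethynyl}phenol
Product: 19 selaginellin, via triarylmethylium chloride 18 (not isolated)
Conditions: aq. HCl, MeOH–THF, rt to 40 °C; then aq. NaHCO3
Reagents that add atoms: none
Why: Acidic cleavage of the three aryl MOM acetals; the tertiary carbinol ionises to cation 18, a stabilised triarylmethane-dye cation of low electrophilicity, and neutralisation removes a phenolic proton to give the quinone methide (fuchsone formation). The primary benzylic alcohol should not ionise under dilute acid.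

## Compound list

1 | 4-(methoxymethoxy)benzaldehyde | COCOc1ccc(C=O)cc1 | starting material
2 | triethyl 4-phosphonocrotonate, ethyl (2E)-4-(diethoxyphosphoryl)but-2-enoate | CCOC(=O)/C=C/CP(=O)(OCC)OCC | starting material
3 | ethyl (2E,4E)-5-[4-(methoxymethoxy)phenyl]penta-2,4-dienoate | CCOC(=O)/C=C/C=C/c1ccc(OCOC)cc1 | intermediate
4 | (2E,4E)-5-[4-(methoxymethoxy)phenyl]penta-2,4-dien-1-ol | OC/C=C/C=C/c1ccc(OCOC)cc1 | intermediate
5 | propiolic acid (prop-2-ynoic acid) | OC(=O)C#C | starting material
6 | (2E,4E)-5-[4-(methoxymethoxy)phenyl]penta-2,4-dien-1-yl prop-2-ynoate | C#CC(=O)OC/C=C/C=C/c1ccc(OCOC)cc1 | intermediate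
7 | (2E,4E)-5-[4-(methoxymethoxy)phenyl]penta-2,4-dien-1-yl 4-hydroxy-4-[4-(methoxymethoxy)phenyl]but-2-ynoate (racemic) | COCOc1ccc(cc1)C(O)C#CC(=O)OC/C=C/C=C/c1ccc(OCOC)cc1 | intermediate
8 | (2E,4E)-5-[4-(methoxymethoxy)phenyl]penta-2,4-dien-1-yl 4-[4-(methoxymethoxy)phenyl]-4-oxobut-2-ynoate | COCOc1ccc(cc1)C(=O)C#CC(=O)OC/C=C/C=C/c1ccc(OCOC)cc1 | intermediate
9 | cis-7-[4-(methoxymethoxy)benzoyl]-6-[4-(methoxymethoxy)phenyl]-3a,6-dihydroisobenzofuran-1(3H)-one (racemic, one enantiomer drawn) | O=C1OC[C@H]2C=C[C@@H](c3ccc(OCOC)cc3)C(C(=O)c3ccc(OCOC)cc3)=C12 | intermediate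
10 | 7-[4-(methoxymethoxy)benzoyl]-6-[4-(methoxymethoxy)phenyl]isobenzofuran-1(3H)-one | O=C1OCc2ccc(-c3ccc(OCOC)cc3)c(C(=O)c3ccc(OCOC)cc3)c12 | intermediate
11 | 1-bromo-4-(methoxymethoxy)benzene | COCOc1ccc(Br)cc1 | starting material
12 | dichlorocerium alkoxide of 7-{hydroxybis[4-(methoxymethoxy)phenyl]methyl}-6-[4-(methoxymethoxy)phenyl]isobenzofuran-1(3H)-one | Cl[Ce](Cl)OC(c1ccc(OCOC)cc1)(c1ccc(OCOC)cc1)c1c(-c2ccc(OCOC)cc2)ccc2COC(=O)c12 | intermediate
13 | 7-(hydroxymethyl)-3,3,4-tris[4-(methoxymethoxy)phenyl]isobenzofuran-1(3H)-one | OCc1ccc(-c2ccc(OCOC)cc2)c2c1C(=O)OC2(c1ccc(OCOC)cc1)c1ccc(OCOC)cc1 | intermediate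
14 | 7-(hydroxymethyl)-3,3,4-tris[4-(methoxymethoxy)phenyl]-1,3-dihydroisobenzofuran-1-ol (racemic lactol) | OCc1ccc(-c2ccc(OCOC)cc2)c2c1C(O)OC2(c1ccc(OCOC)cc1)c1ccc(OCOC)cc1 | intermediate
15 | (2-ethynyl-3-{hydroxybis[4-(methoxymethoxy)phenyl]methyl}-4-[4-(methoxymethoxy)phenyl]phenyl)methanol | OCc1ccc(-c2ccc(OCOC)cc2)c(C(O)(c2ccc(OCOC)cc2)c2ccc(OCOC)cc2)c1C#C | intermediate
16 | 4-iodophenol | Oc1ccc(I)cc1 | starting material
17 | 4-{[2-(hydroxymethyl)-6-{hydroxybis[4-(methoxymethoxy)phenyl]methyl}-5-[4-(methoxymethoxy)phenyl]phenyl]ethynyl}phenol | OCc1ccc(-c2ccc(OCOC)cc2)c(C(O)(c2ccc(OCOC)cc2)c2ccc(OCOC)cc2)c1C#Cc1ccc(O)cc1 | intermediate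
18 | {3-(hydroxymethyl)-6-(4-hydroxyphenyl)-2-[(4-hydroxyphenyl)ethynyl]phenyl}bis(4-hydroxyphenyl)methylium chloride | [Cl-].OCc1ccc(-c2ccc(O)cc2)c([C+](c2ccc(O)cc2)c2ccc(O)cc2)c1C#Cc1ccc(O)cc1 | intermediate
19 | selaginellin | O=C1C=CC(=C(c2ccc(O)cc2)c2c(-c3ccc(O)cc3)ccc(CO)c2C#Cc2ccc(O)cc2)C=C1 | target

## Step count and risk

Total step count: 11. Longest linear sequence: 11 steps (1 to 19); compounds 2, 5, 11 and 16 enter as purchased building blocks.

**Step 6 (key step).**
- Risk: slow cyclisation, because the ester must leave its preferred s-trans conformation. At the temperature then needed, the electron-rich dienyl ester may ionise (loss of carboxylate, allylic scrambling), or bimolecular cycloaddition and oligomerisation of the ynone may take over.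
- Fallback: a bimolecular Diels–Alder reaction that sets out from dienol 4 and aldehyde 1 and returns at 10. Lithiated methyl propiolate would add to 1 to give methyl 4-hydroxy-4-[4-(methoxymethoxy)phenyl]but-2-ynoate F1, and MnO2 would oxidise it to methyl 4-[4-(methoxymethoxy)phenyl]-4-oxobut-2-ynoate F2. Heating F2 with 4 in toluene should give methyl cis-6-(hydroxymethyl)-2-[4-(methoxymethoxy)benzoyl]-3-[4-(methoxymethoxy)phenyl]cyclohexa-1,4-diene-1-carboxylate F3. DDQ would convert it to methyl 6-(hydroxymethyl)-2-[4-(methoxymethoxy)benzoyl]-3-[4-(methoxymethoxy)phenyl]benzoate F4, which should lactonise under a trace of acid to 10.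
- Regiochemistry of the fallback: it rests on orbital matching only. The ketone is the stronger acceptor, so the ester-bearing alkyne carbon is the more electrophilic; the aryl group is the stronger donor, so the CH2OH-bearing diene terminus has the larger coefficient. The wrong regioisomer cannot lactonise, which should make separation easy.

**Step 7.**
- Risk: competing attack of the aryl nucleophile on the lactone carbonyl, or failure of 1,2-addition at the doubly ortho-substituted ketone (electron transfer or conjugate addition into the aroyl ring).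
- Fallback: mask the competing electrophile as a carboxylate, setting out from 10 and returning at 13. Saponification (KOH, aq. THF) would give potassium 6-(hydroxymethyl)-2-[4-(methoxymethoxy)benzoyl]-3-[4-(methoxymethoxy)phenyl]benzoate F5. The dried salt would be treated with excess 4-(methoxymethoxy)phenylmagnesium bromide, to which a carboxylate is inert, as in the classical preparation of 3,3-diarylphthalides from ortho-aroylbenzoate salts. On acidic work-up the carbinol acid should close to 13.

**Step 9.**
- Risk: the gem-diaryl lactol may stay closed, so that too little aldehyde is available to the diazophosphonate anion. Conversion is then slow and base-induced addition of an alkoxide to the newly formed alkyne has time to compete.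
- Fallback: olefination and elimination, from 14 back to 15. Excess Ph3P=CHCl (from (chloromethyl)triphenylphosphonium chloride and NaN(SiMe3)2), the usual way to drive Wittig reactions of lactols, should give (2-(2-chloroethenyl)-3-{hydroxybis[4-(methoxymethoxy)phenyl]methyl}-4-[4-(methoxymethoxy)phenyl]phenyl)methanol F6 as a mixture of double-bond isomers. Excess LiN(iPr)2 at −78 °C should then dehydrochlorinate it to 15.

**Step 11.**
- Risk: acid-promoted hydration of the electron-rich diaryl alkyne, or cation-initiated cyclisation onto it, while the MOM ethers are being cleaved; a lesser risk is etherification of the benzylic alcohol by methanol.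
- Fallback: reverse the order of the last two operations, from 15 to 19. Terminal alkyne 15, whose triple bond is much less prone to protonation, would be deprotected under the step 11 conditions to 4-{[2-ethynyl-3-(hydroxymethyl)-6-(4-hydroxyphenyl)phenyl](4-hydroxyphenyl)methylidene}cyclohexa-2,5-dien-1-one F7. Sonogashira coupling of F7 with 16 under the step 10 conditions should then give 19 directly.

## Further compounds

F1 | step 6 | methyl 4-hydroxy-4-[4-(methoxymethoxy)phenyl]but-2-ynoate (racemic) | COC(=O)C#CC(O)c1ccc(OCOC)cc1
F2 | step 6 | methyl 4-[4-(methoxymethoxy)phenyl]-4-oxobut-2-ynoate | COC(=O)C#CC(=O)c1ccc(OCOC)cc1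
F3 | step 6 | methyl cis-6-(hydroxymethyl)-2-[4-(methoxymethoxy)benzoyl]-3-[4-(methoxymethoxy)phenyl]cyclohexa-1,4-diene-1-carboxylate (racemic, one enantiomer drawn) | COC(=O)C1=C(C(=O)c2ccc(OCOC)cc2)[C@H](c2ccc(OCOC)cc2)C=C[C@@H]1CO
F4 | step 6 | methyl 6-(hydroxymethyl)-2-[4-(methoxymethoxy)benzoyl]-3-[4-(methoxymethoxy)phenyl]benzoate | COC(=O)c1c(CO)ccc(-c2ccc(OCOC)cc2)c1C(=O)c1ccc(OCOC)cc1
F5 | step 7 | potassium 6-(hydroxymethyl)-2-[4-(methoxymethoxy)benzoyl]-3-[4-(methoxymethoxy)phenyl]benzoate | [K+].[O-]C(=O)c1c(CO)ccc(-c2ccc(OCOC)cc2)c1C(=O)c1ccc(OCOC)cc1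
F6 | step 9 | (2-(2-chloroethenyl)-3-{hydroxybis[4-(methoxymethoxy)phenyl]methyl}-4-[4-(methoxymethoxy)phenyl]phenyl)methanol (mixture of double-bond isomers) | OCc1ccc(-c2ccc(OCOC)cc2)c(C(O)(c2ccc(OCOC)cc2)c2ccc(OCOC)cc2)c1C=CCl
F7 | step 11 | 4-{[2-ethynyl-3-(hydroxymethyl)-6-(4-hydroxyphenyl)phenyl](4-hydroxyphenyl)methylidene}cyclohexa-2,5-dien-1-one | O=C1C=CC(=C(c2ccc(O)cc2)c2c(-c3ccc(O)cc3)ccc(CO)c2C#C)C=C1
A1 | alternative 1 | methyl 2-bromo-3-({[tert-butyl(dimethyl)silyl]oxy}methyl)-6-iodobenzoate | COC(=O)c1c(I)ccc(CO[Si](C)(C)C(C)(C)C)c1Br
A2 | alternative 1 | methyl 3-({[tert-butyl(dimethyl)silyl]oxy}methyl)-6-[4-(methoxymethoxy)phenyl]-2-{[4-(methoxymethoxy)phenyl]ethynyl}benzoate | COC(=O)c1c(-c2ccc(OCOC)cc2)ccc(CO[Si](C)(C)C(C)(C)C)c1C#Cc1ccc(OCOC)cc1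
A3 | alternative 2 | tert-butyl[(4-fluoro-3-iodo-2-{[4-(methoxymethoxy)phenyl]ethynyl}phenyl)methoxy]dimethylsilane | CC(C)(C)[Si](C)(C)OCc1ccc(F)c(I)c1C#Cc1ccc(OCOC)cc1
A4 | alternative 2 | 3-alkynylbenzyne derived from A3 (aryne across C1–C2 of ring A) | CC(C)(C)[Si](C)(C)OCC1=C(C#Cc2ccc(OCOC)cc2)C#CC=C1
A5 | alternative 2 | [3-({[tert-butyl(dimethyl)silyl]oxy}methyl)-6-[4-(methoxymethoxy)phenyl]-2-{[4-(methoxymethoxy)phenyl]ethynyl}phenyl]bis[4-(methoxymethoxy)phenyl]methanol | CC(C)(C)[Si](C)(C)OCc1ccc(-c2ccc(OCOC)cc2)c(C(O)(c2ccc(OCOC)cc2)c2ccc(OCOC)cc2)c1C#Cc1ccc(OCOC)cc1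
A6 | alternative 3 | 1,5-bis[4-(methoxymethoxy)phenyl]penta-2,4-diyn-1-one | COCOc1ccc(cc1)C(=O)C#CC#Cc1ccc(OCOC)cc1
A7 | alternative 3 | [3-(hydroxymethyl)-6-[4-(methoxymethoxy)phenyl]-2-{[4-(methoxymethoxy)phenyl]ethynyl}phenyl][4-(methoxymethoxy)phenyl]methanone | OCc1ccc(-c2ccc(OCOC)cc2)c(C(=O)c2ccc(OCOC)cc2)c1C#Cc1ccc(OCOC)cc1
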